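The route rests on cutting C13–C14 of ring D. Ring D (C13–C18) bears an exocyclic C12=C13 alkene with C11 syn to the C14 methylene and H-12 syn to C18, which is what anti addition of a carbon nucleophile and a proton across a C12≡C13 alkyne leaves behind. A gold-catalysed enol–yne carbocyclisation therefore closes ring D and fixes the alkene geometry in one operation. Its precursor is the complete ring E: C18 carries the sclareolide-derived left half through the C12≡C13 alkyne, and C17 carries, cis to it, a 2-silyloxyallyl arm. That cis pair is set by an endo Diels–Alder reaction of a left-half dienyne with methacrolein.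

Key step: step 17

Numbering: C1–C10 left decalin, C11–C12–C13 linker, ring D = C13–C18, ring E = C17–C22; "left half" means the 3β-TBSO-4,4,8β,10β-tetramethyl-trans-decalin (5α-H, 8α-H, 9α-H) attached through C11 on C9.

Assumption: the (S)-oxazaborolidinium catalyst of step 10 is taken to deliver the diene to the face of methacrolein that gives the (1S,2S)-cyclohexene 15; if the sense is the opposite, the (R)-catalyst is used and nothing else changes.

Step 1
Reactants: 1 (+)-sclareolide
Product: 2 3β-hydroxysclareolide
Conditions: cytochrome P450 BM3 (CYP102A1) variant selective for C3, glucose dehydrogenase, NADP+ (cat.), D-glucose, air, phosphate buffer pH 8/DMSO, 25 °C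
Reagents that add atoms: dioxygen O=O
Why: Enzymatic C–H hydroxylation: engineered P450 BM3 variants are known to oxidise sclareolide selectively at the C3 methylene from its open equatorial side, which sets C3 as the 3β (equatorial) alcohol.

Step 2
Reactants: 2 3β-hydroxysclareolide
Product: 3 3β-(tert-butyldimethylsilyloxy)sclareolide
Conditions: TBSOTf, 2,6-lutidine, CH2Cl2, 0 °C
Reagents that add atoms: tert-butyldimethylsilyl triflate CC(C)(C)[Si](C)(C)OS(=O)(=O)C(F)(F)F
Why: Silyl ether formation with a silyl triflate, which is reactive enough for the neopentyl-type 3β-alcohol and leaves the lactone alone.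

Step 3
Reactants: 3 3β-(tert-butyldimethylsilyloxy)sclareolide
Product: 4 8α-hydroxy Weinreb amide
Conditions: MeNH(OMe)·HCl, AlMe3, CH2Cl2, 0 °C to rt
Reagents that add atoms: N,O-dimethylhydroxylamine hydrochloride CNOC.Cl
Why: Weinreb aminolysis of the lactone by the chloro(methyl)aluminium amide opens the ring at the acyl carbon, freeing the 8α tertiary alcohol and giving an amide that can later be stopped at the aldehyde.

Step 4
Reactants: 4 8α-hydroxy Weinreb amide
Product: 5 8-methylene Weinreb amide
Conditions: SOCl2, pyridine, CH2Cl2, −78 °C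
Reagents that add atoms: none
Why: Chlorosulfite dehydration (E2) of the equatorial tertiary alcohol at low temperature takes its proton chiefly from the freely rotating methyl group and should give mainly the exocyclic alkene, any Δ7 isomer converging in step 5.

Step 5
Reactants: 5 8-methylene Weinreb amide
Product: 6 saturated Weinreb amide (8α-H, 8β-methyl)
Conditions: H2 (1 atm), PtO2, EtOAc, rt
Reagents that add atoms: none
Why: Heterogeneous catalytic hydrogenation delivers hydrogen to the α face, away from the axial C10 methyl, which sets C8 with 8α-H and the axial 8β-methyl.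

Step 6
Reactants: 6 saturated Weinreb amide (8α-H, 8β-methyl); 7 dimethyl (1-diazo-2-oxopropyl)phosphonate
Product: 9 left-half terminal alkyne, via left-half C12 aldehyde 8 (not isolated)
Conditions: i-Bu2AlH, CH2Cl2, −78 °C; then MeOH, K2CO3, 7, 0 °C to rt
Reagents that add atoms: none
Why: Partial reduction of the Weinreb amide stops at the aldehyde (stable chelated hemiaminal) and the Ohira–Bestmann variant of the Seyferth–Gilbert homologation then adds C13 as a terminal alkyne under conditions too mild to epimerise C9.

Step 7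
Reactants: 9 left-half terminal alkyne
Product: 10 left-half ynal
Conditions: n-BuLi, THF, −78 °C; DMF; inverse quench into aqueous KH2PO4
Reagents that add atoms: N,N-dimethylformamide CN(C)C=O
Why: Formylation of the lithium acetylide with DMF adds C18 as the ynal carbon.

Step 8
Reactants: 10 left-half ynal; 11 1-(triphenylphosphoranylidene)propan-2-one
Product: 12 (E)-enynone
Conditions: CH2Cl2, rt
Reagents that add atoms: none
Why: Wittig olefination with a stabilised ylide gives the E enone, which later places the alkyne on the outside of the s-cis diene.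

Step 9
Reactants: 12 (E)-enynone
Product: 13 2-silyloxy dienyne
Conditions: TBSOTf, Et3N, CH2Cl2, −78 to 0 °C
Reagents that add atoms: tert-butyldimethylsilyl triflate CC(C)(C)[Si](C)(C)OS(=O)(=O)C(F)(F)F
Why: Soft enolisation of the methyl ketone with a silyl triflate and an amine gives the cross-conjugated 2-silyloxy diene, the methyl group being the only enolisable position.

Step 10
Reactants: 13 2-silyloxy dienyne; 14 methacrolein
Product: 15 Diels–Alder aldehyde (ring E with C17 and C18 set)
Conditions: (S)-3,3-diphenyl-1-(o-tolyl)tetrahydro-1H,3H-pyrrolo[1,2-c][1,3,2]oxazaborole (20 mol%), HNTf2 (18 mol%), 14 (3 equiv), CH2Cl2, −78 °C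
Reagents that add atoms: none
Why: Catalytic enantioselective Diels–Alder reaction in which the 2-silyloxy group steers C21 to the β carbon of methacrolein (para adduct), the endo orientation of the boron-bound formyl group puts CHO cis to the E alkynyl substituent so that C17 and C18 arise together, and the chiral oxazaborolidinium ion chooses the face that fixes their absolute configuration independently of the remote left half.

Step 11
Reactants: 16 triphenylphosphine hydrobromide; 17 methyl vinyl ether
Product: 18 (1-methoxyethyl)triphenylphosphonium bromide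
Conditions: CH2Cl2, 0 °C to rt
Reagents that add atoms: none
Why: Markovnikov addition of the phosphonium hydrobromide across the enol ether through the oxocarbenium ion, a standard preparation of α-alkoxyalkyl phosphonium salts.

Step 12
Reactants: 15 Diels–Alder aldehyde; 18 (1-methoxyethyl)triphenylphosphonium bromide
Product: 19 bis(enol ether)
Conditions: 18, KN(SiMe3)2, THF, −78 to 0 °C; then 15
Reagents that add atoms: none
Why: Wittig olefination of the non-enolisable neopentyl aldehyde with the α-methoxyethylidene ylide gives the methyl enol ether of the future acetonyl arm (alkene geometry without consequence) and leaves the silyl enol ether untouched.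

Step 13
Reactants: 19 bis(enol ether)
Product: 20 C19-methyl ketone
Conditions: benzyltrimethylammonium fluoride (dried, 1.0 equiv), MeI (excess), 4 Å sieves, THF, 0 °C
Reagents that add atoms: iodomethane CI
Why: Fluoride-triggered regiospecific alkylation of the silyl enol ether through its ammonium enolate, iodomethane entering C19 from the face opposite the C18 alkynyl group and the C17 arm, which sets the C19 methyl trans to the alkyne under kinetic control.

Step 14
Reactants: 20 C19-methyl ketone
Product: 22 hydroxy methyl ketone, via C20 carbinol enol ether 21 (not isolated)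
Conditions: MeAl(O-2,6-t-Bu2-4-MeC6H2)2 (3 equiv, from AlMe3 and the phenol), toluene, −78 °C; MeLi; then 1 M HCl, THF, 0 °C to rt
Reagents that add atoms: methyllithium [Li]C; water O
Why: Amphiphilic carbonyl methylation: the bulky aluminium aryloxide binds the ketone on its equatorial side and methyllithium adds axially, which sets C20 with an axial methyl and an equatorial hydroxyl cis to the alkyne, and the acidic work-up hydrolyses the enol ether to the methyl ketone.

Step 15
Reactants: 22 hydroxy methyl ketone
Product: 23 C20 triethylsilyl ether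
Conditions: TESOTf, 2,6-lutidine, CH2Cl2, −78 to 0 °C; aqueous citric acid work-up
Reagents that add atoms: triethylsilyl triflate CC[Si](CC)(CC)OS(=O)(=O)C(F)(F)F
Why: Silylation of the tertiary alcohol with a silyl triflate, any silyl enol ether of the methyl ketone being cleaved again in the mildly acidic work-up.

Step 16
Reactants: 23 C20 triethylsilyl ether
Product: 24 cyclisation precursor (terminal silyl enol ether)
Conditions: LiN(i-Pr)2, THF, −78 °C; TBSCl, DMPU, −78 to 0 °C
Reagents that add atoms: tert-butyldimethylsilyl chloride CC(C)(C)[Si](C)(C)Cl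
Why: Kinetic deprotonation at the methyl group (the C16 methylene is neopentyl) followed by O-silylation gives the terminal 2-silyloxyallyl arm.

Step 17
Reactants: 24 cyclisation precursor (terminal silyl enol ether)
Product: 25 tetracyclic C15 ketone
Conditions: [Au(NCMe){P(t-Bu)2(2-biphenylyl)}]SbF6 (5 mol%), CH2Cl2/MeOH 10:1, rt; Et3N quench
Reagents that add atoms: none
Why: The cationic monovalent gold complex binds the C12≡C13 alkyne as a π-acid, the terminal carbon C14 of the silyl enol ether attacks C13 from the side opposite the metal, the oxocarbenium ion gives its silyl group to methanol, and the C12 vinylgold is protonated with retention. The closest known reaction is the gold-catalysed exo-dig carbocyclisation of silyl enol ethers onto alkynes, a Conia-ene variant. Ring D (C13–C18) closes in the 6-exo-dig mode with C12 left outside the ring; the 7-endo alternative at C12 is disfavoured by the tether length and by the chair in which the axial C17 arm sits next to the equatorial C18 alkyne. No stereocentre is created, but the alkene geometry (C11 syn to C14, H-12 syn to C18) is fixed by the anti addition. The cis ring fusion follows from the cis relation of the C17 arm and the C18 alkyne set in step 10, and the methyl ketone enol ether has a single nucleophilic carbon, so one constitutional and one geometric isomer should form.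

Step 18
Reactants: 25 tetracyclic C15 ketone
Product: 26 C15 alcohols (epimer mixture)
Conditions: NaBH4, CeCl3·7H2O, MeOH/THF, −40 °C
Reagents that add atoms: none
Why: Luche 1,2-reduction at low temperature converts the β,γ-unsaturated ketone into the alcohol before any base can move the alkene into conjugation, the C15 configuration being of no consequence.

Step 19
Reactants: 26 C15 alcohols (epimer mixture)
Product: 27 C15 S-methyl xanthates
Conditions: NaH, imidazole (cat.), THF, 0 °C to rt; CS2; MeI
Reagents that add atoms: carbon disulfide S=C=S; iodomethane CI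
Why: Xanthate formation from the alkoxide, CS2 and MeI prepares the Barton–McCombie deoxygenation.

Step 20
Reactants: 27 C15 S-methyl xanthates
Product: 28 bis-silyl ether of the target
Conditions: n-Bu3SnH (0.3 M), AIBN (cat.), toluene, 90 °C
Reagents that add atoms: none
Why: Barton–McCombie radical deoxygenation, run at high stannane concentration so that hydrogen transfer to the homoallylic C15 radical outruns the reversible 3-exo closure that could scramble the C12=C13 geometry.

Step 21
Reactants: 28 bis-silyl ether of the target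
Product: 29 CNP0338143.1
Conditions: n-Bu4NF, THF, 60 °C
Reagents that add atoms: none
Why: Fluoride cleaves both silyl ethers, the hindered 3β ether needing heat, and touches nothing else.

Compound list

1 | (+)-sclareolide | O=C1C[C@H]2[C@@](C)(CC[C@H]3C(C)(C)CCC[C@]23C)O1 | starting material
2 | 3β-hydroxysclareolide | O=C1C[C@H]2[C@@](C)(CC[C@H]3C(C)(C)[C@@H](O)CC[C@]23C)O1 | intermediate
3 | 3β-(tert-butyldimethylsilyloxy)sclareolide | O=C1C[C@H]2[C@@](C)(CC[C@H]3C(C)(C)[C@@H](O[Si](C)(C)C(C)(C)C)CC[C@]23C)O1 | intermediate
4 | 8α-hydroxy Weinreb amide (ring-opened lactone: C11H2–C12(=O)N(OMe)Me on C9, tertiary 8α-OH, 3β-OTBS) | CON(C)C(=O)C[C@H]2[C@](C)(O)CC[C@H]3C(C)(C)[C@@H](O[Si](C)(C)C(C)(C)C)CC[C@]23C | intermediate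
5 | 8-methylene Weinreb amide (exocyclic C8=CH2) | CON(C)C(=O)C[C@H]2C(=C)CC[C@H]3C(C)(C)[C@@H](O[Si](C)(C)C(C)(C)C)CC[C@]23C | intermediate
6 | saturated Weinreb amide (8α-H, axial 8β-methyl) | CON(C)C(=O)C[C@H]2[C@@H](C)CC[C@H]3C(C)(C)[C@@H](O[Si](C)(C)C(C)(C)C)CC[C@]23C | intermediate
7 | dimethyl (1-diazo-2-oxopropyl)phosphonate | COP(=O)(OC)C(=[N+]=[N-])C(C)=O | starting material
8 | left-half C12 aldehyde (left half–C11H2–CHO) | O=CC[C@H]2[C@@H](C)CC[C@H]3C(C)(C)[C@@H](O[Si](C)(C)C(C)(C)C)CC[C@]23C | intermediate
9 | left-half terminal alkyne (left half–C11H2–C12≡C13H) | C#CC[C@H]2[C@@H](C)CC[C@H]3C(C)(C)[C@@H](O[Si](C)(C)C(C)(C)C)CC[C@]23C | intermediate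
10 | left-half ynal (left half–C11H2–C12≡C13–C18HO) | O=CC#CC[C@H]2[C@@H](C)CC[C@H]3C(C)(C)[C@@H](O[Si](C)(C)C(C)(C)C)CC[C@]23C | intermediate
11 | 1-(triphenylphosphoranylidene)propan-2-one | CC(=O)C=P(c1ccccc1)(c1ccccc1)c1ccccc1 | starting material
12 | (E)-enynone (C21H3–C20(=O)–C19H=C18H–C13≡C12–C11H2–left half) | CC(=O)/C=C/C#CC[C@H]2[C@@H](C)CC[C@H]3C(C)(C)[C@@H](O[Si](C)(C)C(C)(C)C)CC[C@]23C | intermediate
13 | 2-silyloxy dienyne (C21H2=C20(OTBS)–C19H=C18H–C≡C–CH2–left half, E) | C=C(O[Si](C)(C)C(C)(C)C)/C=C/C#CC[C@H]2[C@@H](C)CC[C@H]3C(C)(C)[C@@H](O[Si](C)(C)C(C)(C)C)CC[C@]23C | intermediate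
14 | methacrolein (2-methylprop-2-enal) | CC(=C)C=O | starting material
15 | Diels–Alder aldehyde: (1S,2S)-4-(tert-butyldimethylsilyloxy)-1-methyl-2-(3-left-half-prop-1-ynyl)cyclohex-3-ene-1-carbaldehyde (CHO on C17 cis to the alkynyl group on C18) | C1(O[Si](C)(C)C(C)(C)C)=C[C@@H](C#CC[C@H]3[C@@H](C)CC[C@H]4C(C)(C)[C@@H](O[Si](C)(C)C(C)(C)C)CC[C@]34C)[C@@](C)(C=O)CC1 | intermediate
16 | triphenylphosphine hydrobromide | [PH+](c1ccccc1)(c1ccccc1)c1ccccc1.[Br-] | starting material
17 | methyl vinyl ether | COC=C | starting material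
18 | (1-methoxyethyl)triphenylphosphonium bromide (racemic) | COC(C)[P+](c1ccccc1)(c1ccccc1)c1ccccc1.[Br-] | intermediate
19 | bis(enol ether): 15 with C17–CH=C(OMe)CH3 in place of CHO (E/Z mixture) | C1(O[Si](C)(C)C(C)(C)C)=C[C@@H](C#CC[C@H]3[C@@H](C)CC[C@H]4C(C)(C)[C@@H](O[Si](C)(C)C(C)(C)C)CC[C@]34C)[C@@](C)(C=C(C)OC)CC1 | intermediate
20 | C19-methyl ketone: ring-E cyclohexanone (C20=O), 19-CH3 trans to the C18 alkynyl group, C17 bearing CH3 and CH=C(OMe)CH3 | C[C@@H]1[C@@H](C#CC[C@H]3[C@@H](C)CC[C@H]4C(C)(C)[C@@H](O[Si](C)(C)C(C)(C)C)CC[C@]34C)[C@@](C)(C=C(C)OC)CCC1=O | intermediate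
21 | C20 carbinol enol ether: 20 after methyl addition (20-OH cis to the alkynyl group) | C[C@@H]1[C@@H](C#CC[C@H]3[C@@H](C)CC[C@H]4C(C)(C)[C@@H](O[Si](C)(C)C(C)(C)C)CC[C@]34C)[C@@](C)(C=C(C)OC)CC[C@@]1(C)O | intermediate
22 | hydroxy methyl ketone: as 21 with C17–CH2C(=O)CH3 | C[C@@H]1[C@@H](C#CC[C@H]3[C@@H](C)CC[C@H]4C(C)(C)[C@@H](O[Si](C)(C)C(C)(C)C)CC[C@]34C)[C@@](C)(CC(C)=O)CC[C@@]1(C)O | intermediate
23 | C20 triethylsilyl ether of 22 | C[C@@H]1[C@@H](C#CC[C@H]3[C@@H](C)CC[C@H]4C(C)(C)[C@@H](O[Si](C)(C)C(C)(C)C)CC[C@]34C)[C@@](C)(CC(C)=O)CC[C@@]1(C)O[Si](CC)(CC)CC | intermediate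
24 | cyclisation precursor: 23 as its terminal tert-butyldimethylsilyl enol ether (C17–CH2–C(OTBS)=CH2) | C[C@@H]1[C@@H](C#CC[C@H]3[C@@H](C)CC[C@H]4C(C)(C)[C@@H](O[Si](C)(C)C(C)(C)C)CC[C@]34C)[C@@](C)(CC(=C)O[Si](C)(C)C(C)(C)C)CC[C@@]1(C)O[Si](CC)(CC)CC | intermediate
25 | tetracyclic C15 ketone: ring D closed, (E)-C12=C13, 3β-OTBS, 20-OTES | C[C@@H]1[C@H]2/C(=C/C[C@H]3[C@@H](C)CC[C@H]4C(C)(C)[C@@H](O[Si](C)(C)C(C)(C)C)CC[C@]34C)CC(=O)C[C@@]2(C)CC[C@@]1(C)O[Si](CC)(CC)CC | intermediate
26 | C15 alcohols (both C15 epimers) | C[C@@H]1[C@H]2/C(=C/C[C@H]3[C@@H](C)CC[C@H]4C(C)(C)[C@@H](O[Si](C)(C)C(C)(C)C)CC[C@]34C)CC(O)C[C@@]2(C)CC[C@@]1(C)O[Si](CC)(CC)CC | intermediate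
27 | C15 S-methyl xanthates (both C15 epimers) | C[C@@H]1[C@H]2/C(=C/C[C@H]3[C@@H](C)CC[C@H]4C(C)(C)[C@@H](O[Si](C)(C)C(C)(C)C)CC[C@]34C)CC(OC(=S)SC)C[C@@]2(C)CC[C@@]1(C)O[Si](CC)(CC)CC | intermediate
28 | bis-silyl ether of the target (3β-OTBS, 20-OTES) | C[C@@H]1[C@H]2/C(=C/C[C@H]3[C@@H](C)CC[C@H]4C(C)(C)[C@@H](O[Si](C)(C)C(C)(C)C)CC[C@]34C)CCC[C@@]2(C)CC[C@@]1(C)O[Si](CC)(CC)CC | intermediate
29 | CNP0338143.1 | C[C@@H]1[C@H]2/C(=C/C[C@H]3[C@@H](C)CC[C@H]4C(C)(C)[C@@H](O)CC[C@]34C)CCC[C@@]2(C)CC[C@@]1(C)O | target

Total step count: 21. Longest linear sequence: 20 steps (1–10 and 12–21, from (+)-sclareolide); step 11 is a one-step side branch.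

The three steps most likely to fail, most risky first.

First, the gold cyclisation (step 17). The enol ether may give up its silyl group to methanol faster than it attacks the hindered internal alkyne, or closure may drift to C12 (7-endo). The fallback sets out from 24 and comes back at 25. Stoichiometric HgCl2 with hexamethyldisilazane in CH2Cl2 should bring about the same anti carbocyclisation and leave mercury on C12 in the isolable vinylmercury chloride F1. NaI and aqueous HCl then replace mercury by hydrogen with retention of the alkene geometry.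

Second, the Diels–Alder reaction (step 10). Endo and facial selectivity may be insufficient with the α-methyl dienophile, and because the left half is remote, the wrong ring-E series would be hard to remove. The fallback sets out from 13 and comes back at 15. The oxazaborolidinium catalyst (using whichever enantiomer gives the 18R adduct here) with 2,2,2-trifluoroethyl acrylate, whose face selectivity is better established, should give the trifluoroethyl ester F2 (C17 configuration immaterial). LiN(i-Pr)2 then MeI alkylates its ester enolate anti to the C18 alkynyl group to give the quaternary ester F3, and i-Bu2AlH at −78 °C reduces it to 15.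

Third, the C19 methylation (step 13). Proton transfer between enolate and product may scramble the regiochemistry or cause double methylation, and the facial preference may be modest. The fallback sets out from 15 and comes back at 20. Simmons–Smith cyclopropanation (Et2Zn, CH2I2) of the silyl enol ether from the face opposite the alkynyl group should give the siloxycyclopropane aldehyde F4. The Wittig reaction of step 12 converts it into the enol ether F5. n-Bu4NF in THF/MeOH then opens the cyclopropanol, so that the ring methylene becomes the C19 methyl group with its configuration already fixed.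

Further compounds

F1 | step 17 | vinylmercury chloride: 25 with HgCl on C12 in place of H-12 (Hg anti to C14) | C[C@@H]1[C@H]2/C(=C(/C[C@H]3[C@@H](C)CC[C@H]4C(C)(C)[C@@H](O[Si](C)(C)C(C)(C)C)CC[C@]34C)\[Hg]Cl)CC(=O)C[C@@]2(C)CC[C@@]1(C)O[Si](CC)(CC)CC
F2 | step 10 | trifluoroethyl ester: 15 with H and CO2CH2CF3 on C17 in place of CH3 and CHO (C17 epimers) | C1(O[Si](C)(C)C(C)(C)C)=C[C@@H](C#CC[C@H]3[C@@H](C)CC[C@H]4C(C)(C)[C@@H](O[Si](C)(C)C(C)(C)C)CC[C@]34C)C(C(=O)OCC(F)(F)F)CC1
F3 | step 10 | quaternary ester: 15 with CO2CH2CF3 in place of CHO | C1(O[Si](C)(C)C(C)(C)C)=C[C@@H](C#CC[C@H]3[C@@H](C)CC[C@H]4C(C)(C)[C@@H](O[Si](C)(C)C(C)(C)C)CC[C@]34C)[C@@](C)(C(=O)OCC(F)(F)F)CC1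
F4 | step 13 | siloxycyclopropane aldehyde: 15 with a CH2 bridge across C19–C20 on the face opposite the alkynyl group | C1[C@@]2(O[Si](C)(C)C(C)(C)C)CC[C@](C)(C=O)[C@H](C#CC[C@H]3[C@@H](C)CC[C@H]4C(C)(C)[C@@H](O[Si](C)(C)C(C)(C)C)CC[C@]34C)[C@@H]12
F5 | step 13 | enol ether: F4 with C17–CH=C(OMe)CH3 in place of CHO | C1[C@@]2(O[Si](C)(C)C(C)(C)C)CC[C@](C)(C=C(C)OC)[C@H](C#CC[C@H]3[C@@H](C)CC[C@H]4C(C)(C)[C@@H](O[Si](C)(C)C(C)(C)C)CC[C@]34C)[C@@H]12
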